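**Retrosynthetic overview**
1. End game on the intact tricycle: C12 ketone reduction; 13,14-epoxidation with formate loss and an O8→O9 acetyl shift; C2 carbinol set through the 3,4-epoxy ketone; OH-directed 3,4-epoxidation.
2. Key disconnection C6–C7 (plus the lactone C–O): an intramolecular γ-chloroallylation of a C7 aldehyde closes the ten-membered ring, sets C6 and C7, and installs Cl and the exo-methylene. The γ-lactone closes in the same flask.
3. C2–C3: acetylide addition of a C3–C6/C16 enyne dichloride made from 1,3-dichloroacetone.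
4. Ring A (C1–C10 and C11–C10 bonds): Diels–Alder reaction of an aminosiloxydiene with an E-enal attached to C4 of a glucose-derived furanose.
5. C7–C10 and all absolute stereochemistry come from diacetone-D-glucose; C8–C17 comes from a propanoate aldol on the 3-ulose. Ring order: ring A, ten-membered ring, γ-lactone, the two oxiranes.

Assumption and convention: briarane numbering (C1–C20) is used for all intermediates, β is the face of ring A that carries C15, and the chloroalkene of 22–28 is drawn as its major E isomer (the Z isomer converges in step 14).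

**Step 1**
Reactants: 1 1,2:5,6-di-O-isopropylidene-α-D-glucofuranose
Product: 2 1,2:5,6-di-O-isopropylidene-α-D-ribo-hexofuranos-3-ulose
Conditions: TEMPO (5 mol %), KBr (10 mol %), NaOCl, NaHCO3, CH2Cl2–H2O, 0 °C; azeotropic drying (toluene)
Reagents that add atoms: none
Why: Oxoammonium (Anelli-type) oxidation of the only free hydroxyl, with no stereocenter touched.

**Step 2**
Reactants: 2 1,2:5,6-di-O-isopropylidene-α-D-ribo-hexofuranos-3-ulose; 3 methyl propanoate
Product: 6 3-O-acetyl-3-C-[(1R)-1-(methoxycarbonyl)ethyl]-1,2:5,6-di-O-isopropylidene-α-D-allofuranose, via lithium enolate 4 (not isolated), via lithium aldolate 5 (not isolated)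
Conditions: 3, LiN(iPr)2, THF–DMPU 4:1, −78 °C; 2, −78 °C; then Ac2O, −78 °C → rt
Reagents that add atoms: acetic anhydride, CC(=O)OC(C)=O
Why: Ester-enolate aldol addition in which the cis-fused 1,2-acetonide blocks the α-face so the carbon enters from the β-face (allo product, sets C8); the Z(O)-enolate reacts through a closed Zimmerman–Traxler array that puts C18 anti to C7 (sets C17, also the thermodynamically preferred epimer of the later lactone); trapping the aldolate as the acetate stops retro-aldol.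

**Step 3**
Reactants: 6 tertiary acetate
Product: 7 3-O-acetyl-3-C-[(1R)-1-(methoxycarbonyl)ethyl]-1,2-O-isopropylidene-α-D-ribo-pentodialdo-1,4-furanose (C10 aldehyde)
Conditions: H5IO6 (1.2 equiv), EtOAc, rt
Reagents that add atoms: none
Why: Periodic acid hydrolyses the more labile terminal acetonide and cleaves the freed 5,6-glycol (Malaprade cleavage), leaving C9 untouched.

**Step 4**
Reactants: 7 C10 aldehyde; 8 2-(triphenyl-λ5-phosphanylidene)propanal
Product: 9 E-enal OHC(C2)–C1(CH3)=C10H on furanose C4 (= C9)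
Conditions: toluene, 80 °C
Reagents that add atoms: none
Why: Wittig olefination with a stabilised ylide gives the E-trisubstituted enal under base-free conditions, so the α-alkoxy aldehyde is not epimerised.

**Step 5**
Reactants: 10 (E)-4-(dimethylamino)but-3-en-2-one
Product: 12 (E)-1-(dimethylamino)pent-1-en-3-one, via lithium dienolate 11 (not isolated)
Conditions: LiN(iPr)2, THF, −78 °C; MeI, −78 → 0 °C
Reagents that add atoms: iodomethane, CI
Why: Kinetic α′-deprotonation of the vinylogous amide followed by SN2 methylation (brings in C20).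

**Step 6**
Reactants: 12 (E)-1-(dimethylamino)pent-1-en-3-one
Product: 14 (1E,3Z)-3-(tert-butyldimethylsilyloxy)-N,N-dimethylpenta-1,3-dien-1-amine, via potassium enolate 13 (not isolated)
Conditions: KN(SiMe3)2, THF, −78 °C; TBSCl, −78 °C → rt
Reagents that add atoms: tert-butyldimethylsilyl chloride, CC(C)(C)[Si](C)(C)Cl
Why: O-silylation of the Z-enolate gives a Rawal-type 1-amino-3-siloxydiene with the methyl group in the reactive outside position.

**Step 7**
Reactants: 9 E-enal; 14 aminosiloxydiene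
Product: 16 ring A enone aldehyde (C12 ketone; 13-ene; 11α-methyl; C2 aldehyde), via Diels–Alder cycloadduct 15 (not isolated)
Conditions: 14 (2 equiv), toluene, 60 °C; then HF (aq) in MeCN, 0 °C
Reagents that add atoms: none
Why: Normal-demand endo Diels–Alder reaction in which nucleophilic C11 bonds to the β-carbon C10 and C14 bonds to C1; A(1,3) strain with C15 holds H9 in the alkene plane so the diene adds anti to quaternary C8, and the E geometry is carried into trans C2/C9 (sets C1 and C10); HF then cleaves the enol ether and β-eliminates Me2NH, and the 11α-methyl is corrected in step 13.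

**Step 8**
Reactants: 16 ring A enone aldehyde
Product: 17 triethylsilyl dienol ether aldehyde (C11=C12(OSiEt3)–C13=C14)
Conditions: Et3SiOTf, Et3N, CH2Cl2, −78 → 0 °C
Reagents that add atoms: triethylsilyl triflate, CC[Si](CC)(CC)OS(=O)(=O)C(F)(F)F
Why: Soft enolisation can only remove H11 because C1 is quaternary, so the cross-conjugated silyl dienol ether forms, which masks the enone and erases the wrong C11 centre.

**Step 9**
Reactants: 18 1,3-dichloropropan-2-one; 19 ethynylmagnesium bromide
Product: 20 1-chloro-2-(chloromethyl)but-3-yn-2-ol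
Conditions: THF, −78 → −30 °C; aq. NH4Cl at −30 °C
Reagents that add atoms: none
Why: Grignard 1,2-addition to the ketone, quenched cold so that the chlorohydrin alkoxide does not close to an oxirane.

**Step 10**
Reactants: 20 1-chloro-2-(chloromethyl)but-3-yn-2-ol
Product: 22 (E)-1-chloro-2-(chloromethyl)but-1-en-3-yne, via tertiary mesylate 21 (not isolated)
Conditions: MsCl, Et3N (3 equiv), CH2Cl2, 0 °C → reflux
Reagents that add atoms: none
Why: Mesylation followed by E2 elimination of a chlorine-acidified CH2Cl proton; the E isomer dominates because Cl avoids the CH2Cl group.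

**Step 11**
Reactants: 17 triethylsilyl dienol ether aldehyde; 22 (E)-1-chloro-2-(chloromethyl)but-1-en-3-yne
Product: 24 2-epi propargylic alcohol (2β-OH), via lithium acetylide 23 (not isolated)
Conditions: AlMe3 + 2,6-di-tert-butyl-4-methylphenol (2 equiv per Al), toluene, rt, to give MeAl(OAr)2 (2 equiv); 17, −78 °C; 22, LiN(SiMe3)2, THF, −78 °C, cannulated in; −78 °C; aqueous work-up
Reagents that add atoms: none
Why: Amphiphilic anti-Felkin carbonyl addition in which the bulky aluminium phenoxide binds the aldehyde from the open Felkin quadrant (anti to C10, past sp2 C14), so the slim acetylide enters from the other face and gives the 2-epi carbinol that steers step 15.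

**Step 12**
Reactants: 24 2-epi propargylic alcohol
Product: 25 (3Z)-dienol
Conditions: H2 (1 atm, 1.0 equiv), Pd/CaCO3 poisoned with Pb(OAc)2 (Lindlar catalyst), quinoline, EtOAc, 0 °C
Reagents that add atoms: none
Why: Lindlar syn semi-hydrogenation gives the Z-alkene, and quinoline poisoning spares the C–Cl bonds and the hindered ring diene.

**Step 13**
Reactants: 25 (3Z)-dienol
Product: 27 seco aldehyde (C7 aldehyde; 8-OAc; 9-O-formate; 11β-methyl enone), via furanose lactol 26 (not isolated)
Conditions: CF3CO2H–H2O 9:1, 0 °C, 40 min; evaporate; NaIO4 (1.2 equiv), THF–pH 6 phosphate buffer, 0 °C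
Reagents that add atoms: none
Why: Acetal and silyl enol ether hydrolysis with kinetic protonation of C11 from the α-face, because the pseudo-axial C9 substituent covers the β-face (sets C11); Malaprade cleavage of the lactol glycol then bares the C7 aldehyde and leaves sugar C1 as the O9 formate, while the tertiary 8-acetate prevents C7–C8 cleavage.

**Step 14**
Reactants: 27 seco aldehyde
Product: 30 chloro macrolactone (ten-membered ring; 7,19-olide; 6α-Cl; 5(16)-ene; 2-epi-OH), via allylchromium dichloride 28 (not isolated), via ring-closed hydroxy ester 29 (not isolated)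
Conditions: CrCl3(thf)3 (15 mol %), Me3SiCl (2 equiv), n-Bu4NBF4 (0.1 M), DMF–THF 1:4, undivided cell, Al anode, reticulated vitreous carbon cathode, 2 mA cm−2, 2.2 F mol−1, 27 added over 10 h (final 2 mM), 25 °C; then aq. citric acid
Reagents that add atoms: none
Why: Proposed new method: cathodic reduction of trivalent to divalent chromium converts the primary allylic chloride into allylchromium 28 by two one-electron transfers (the vinyl C–Cl bond is inert without nickel); fast 1,3-metallotropy funnels both chloroalkene isomers into the E-γ-chloroallyl form, which adds through a chair Zimmerman–Traxler array (Cl and C8 equatorial, hence anti C6/C7) to the Felkin–Anh face of the α-acetoxy aldehyde (OAc anti to the incoming carbon, C9 inside, hence C7 as in the target); this closes the ten-membered ring and creates the exo-methylene, the chromium alkoxide lactonises on the C19 ester, and Me3SiCl strips methoxide from chromium to close the catalytic cycle; the closest known reaction types are the stoichiometric CrCl2 chloroallylation of aldehydes with 1,3-dichloropropene, Nozaki–Hiyama–Kishi allylation macrocyclisation and electrochemically regenerated chromium catalysis, which have never been combined or used for a γ-chloroallyl ring closure.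

**Step 15**
Reactants: 30 chloro macrolactone
Product: 31 3α,4α-epoxy 2-epi-alcohol
Conditions: mCPBA (1.1 equiv), NaHCO3, CH2Cl2, −10 °C
Reagents that add atoms: 3-chloroperoxybenzoic acid, O=C(OO)c1cccc(Cl)c1
Why: Henbest hydroxyl-directed epoxidation in which A(1,3) strain of the Z-alkene holds H2 in the alkene plane, so the 2β-OH lies on the outer face and delivers the peracid there (sets C3 and C4, cis); the enone and the chlorine-deactivated exo-methylene do not react.

**Step 16**
Reactants: 31 3α,4α-epoxy 2-epi-alcohol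
Product: 32 3α,4α-epoxy 2-ketone
Conditions: Dess–Martin periodinane, NaHCO3, CH2Cl2, 0 °C → rt
Reagents that add atoms: none
Why: Dess–Martin oxidation of the only free carbinol under buffered conditions that leave the vinyl oxirane and the allylic chloride intact.

**Step 17**
Reactants: 32 3α,4α-epoxy 2-ketone
Product: 34 2α-acetate (2S), via epoxy alcohol 33 (not isolated)
Conditions: Zn(BH4)2, Et2O, −30 °C; then pyridine, Ac2O, DMAP (cat.), 0 °C
Reagents that add atoms: acetic anhydride, CC(=O)OC(C)=O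
Why: Chelation-controlled Zn(BH4)2 reduction of an α,β-epoxy ketone gives the erythro epoxy alcohol, with hydride coming from the ring periphery (sets C2); the chelated saturated ketone reacts faster than the conjugated C12 enone; acetylation follows in the same flask.

**Step 18**
Reactants: 34 2α-acetate
Product: 37 bis-epoxy 12-ketone (9-OAc; 8-OH), via 9-hydroxy 8-acetate 35 (not isolated), via 9-acetate enone 36 (not isolated)
Conditions: 30 % H2O2 (5 equiv), K2CO3 (0.3 equiv), MeOH–THF 1:1, −10 → 0 °C, 1 h; pH 7 buffer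
Reagents that add atoms: hydrogen peroxide, OO
Why: Weitz–Scheffer epoxidation in which HOO− adds to C14 anti to the axial C15 methyl (α-face, sets C13 and C14); the same mild base methanolyses the labile formate and drives the 1,2-acetyl shift from tertiary O8 to secondary O9; the weakly basic peroxide and the short cold contact spare C11 and the two hindered acetates.

**Step 19**
Reactants: 37 bis-epoxy 12-ketone
Product: 38 CNP0141778.2 (target)
Conditions: CeCl3·7H2O, NaBH4, MeOH, −78 °C
Reagents that add atoms: none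
Why: Luche reduction in which the β-face of the C12 ketone is blocked by the C20 and C15 methyl groups, so hydride enters from the α-face and gives the 12β-alcohol (sets C12) without touching lactone, acetates, oxiranes or chloride.

**Compound list**
1 | 1,2:5,6-di-O-isopropylidene-α-D-glucofuranose | CC1(C)OC[C@@H](O1)[C@H]2O[C@@H]3OC(C)(C)O[C@@H]3[C@H]2O | starting material
2 | 1,2:5,6-di-O-isopropylidene-α-D-ribo-hexofuranos-3-ulose | CC1(C)OC[C@@H](O1)[C@H]2O[C@@H]3OC(C)(C)O[C@@H]3C2=O | intermediate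
3 | methyl propanoate | CCC(=O)OC | starting material
4 | lithium Z(O)-enolate of methyl propanoate (CH3 cis to OLi) | C/C=C(/OC)[O-].[Li+] | intermediate
5 | lithium aldolate (3-C-branched α-D-allofuranose 3-alkoxide) | CC1(C)OC[C@@H](O1)[C@H]2O[C@@H]3OC(C)(C)O[C@@H]3[C@@]2([O-])[C@@H](C)C(=O)OC.[Li+] | intermediate
6 | 3-O-acetyl-3-C-[(1R)-1-(methoxycarbonyl)ethyl]-1,2:5,6-di-O-isopropylidene-α-D-allofuranose | CC1(C)OC[C@@H](O1)[C@H]2O[C@@H]3OC(C)(C)O[C@@H]3[C@@]2(OC(C)=O)[C@@H](C)C(=O)OC | intermediate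
7 | 3-O-acetyl-3-C-[(1R)-1-(methoxycarbonyl)ethyl]-1,2-O-isopropylidene-α-D-ribo-pentodialdo-1,4-furanose (C10 aldehyde) | O=C[C@H]1O[C@@H]2OC(C)(C)O[C@@H]2[C@@]1(OC(C)=O)[C@@H](C)C(=O)OC | intermediate
8 | 2-(triphenyl-λ5-phosphanylidene)propanal | CC(C=O)=P(c1ccccc1)(c1ccccc1)c1ccccc1 | starting material
9 | E-enal OHC(C2)–C1(CH3)=C10H on furanose C4 (= C9) | O=C/C(C)=C/[C@H]1O[C@@H]2OC(C)(C)O[C@@H]2[C@@]1(OC(C)=O)[C@@H](C)C(=O)OC | intermediate
10 | (E)-4-(dimethylamino)but-3-en-2-one | CC(=O)/C=C/N(C)C | starting material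
11 | lithium α′-dienolate of 10 | C=C([O-])/C=C/N(C)C.[Li+] | intermediate
12 | (E)-1-(dimethylamino)pent-1-en-3-one | CCC(=O)/C=C/N(C)C | intermediate
13 | potassium Z-enolate of 12 | C/C=C(\[O-])/C=C/N(C)C.[K+] | intermediate
14 | (1E,3Z)-3-(tert-butyldimethylsilyloxy)-N,N-dimethylpenta-1,3-dien-1-amine | C/C=C(\O[Si](C)(C)C(C)(C)C)/C=C/N(C)C | intermediate
15 | Diels–Alder cycloadduct (14α-NMe2, 11α-CH3, 12-ene silyl enol ether, C2 aldehyde α on C1) | O=C[C@]1(C)[C@H]([C@H](C)C(O[Si](C)(C)C(C)(C)C)=C[C@@H]1N(C)C)[C@H]2O[C@@H]3OC(C)(C)O[C@@H]3[C@@]2(OC(C)=O)[C@@H](C)C(=O)OC | intermediate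
16 | ring A enone aldehyde (C15 β, C2 α, C9 β, 11α-methyl) | O=C[C@]1(C)[C@H]([C@H](C)C(=O)C=C1)[C@H]2O[C@@H]3OC(C)(C)O[C@@H]3[C@@]2(OC(C)=O)[C@@H](C)C(=O)OC | intermediate
17 | triethylsilyl dienol ether aldehyde | O=C[C@]1(C)[C@H](C(C)=C(O[Si](CC)(CC)CC)C=C1)[C@H]2O[C@@H]3OC(C)(C)O[C@@H]3[C@@]2(OC(C)=O)[C@@H](C)C(=O)OC | intermediate
18 | 1,3-dichloropropan-2-one | ClCC(=O)CCl | starting material
19 | ethynylmagnesium bromide | C#C[Mg]Br | starting material
20 | 1-chloro-2-(chloromethyl)but-3-yn-2-ol | C#CC(O)(CCl)CCl | intermediate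
21 | 1-chloro-2-(chloromethyl)but-3-yn-2-yl methanesulfonate | C#CC(CCl)(CCl)OS(C)(=O)=O | intermediate
22 | (E)-1-chloro-2-(chloromethyl)but-1-en-3-yne | Cl/C=C(/CCl)C#C | intermediate
23 | lithium acetylide of 22 | Cl/C=C(/CCl)C#C[Li] | intermediate
24 | 2-epi propargylic alcohol (2β-OH, C3–C4 alkyne) | Cl/C=C(/CCl)C#C[C@H](O)[C@]1(C)[C@H](C(C)=C(O[Si](CC)(CC)CC)C=C1)[C@H]2O[C@@H]3OC(C)(C)O[C@@H]3[C@@]2(OC(C)=O)[C@@H](C)C(=O)OC | intermediate
25 | (3Z)-dienol (2β-OH) | Cl/C=C(/CCl)\C=C/[C@H](O)[C@]1(C)[C@H](C(C)=C(O[Si](CC)(CC)CC)C=C1)[C@H]2O[C@@H]3OC(C)(C)O[C@@H]3[C@@]2(OC(C)=O)[C@@H](C)C(=O)OC | intermediate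
26 | furanose lactol (anomeric mixture), 11β-methyl enone | Cl/C=C(/CCl)\C=C/[C@H](O)[C@]1(C)[C@H]([C@@H](C)C(=O)C=C1)[C@H]2OC(O)[C@H](O)[C@@]2(OC(C)=O)[C@@H](C)C(=O)OC | intermediate
27 | seco aldehyde (C7 aldehyde, 8-OAc, 9-O-formate, C19 methyl ester) | Cl/C=C(/CCl)\C=C/[C@H](O)[C@]1(C)[C@H]([C@@H](C)C(=O)C=C1)[C@@H](OC=O)[C@](C=O)(OC(C)=O)[C@@H](C)C(=O)OC | intermediate
28 | E-γ-chloroallylchromium dichloride | Cl/C=C(/C[Cr](Cl)Cl)\C=C/[C@H](O)[C@]1(C)[C@H]([C@@H](C)C(=O)C=C1)[C@@H](OC=O)[C@](C=O)(OC(C)=O)[C@@H](C)C(=O)OC | intermediate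
29 | ring-closed anti-chlorohydrin methyl ester | C=C1/C=C\[C@H](O)[C@]2(C)[C@H]([C@@H](C)C(=O)C=C2)[C@@H](OC=O)[C@](OC(C)=O)([C@@H](C)C(=O)OC)[C@@H](O)[C@H]1Cl | intermediate
30 | chloro macrolactone (3Z, 5(16)-ene, 6α-Cl, 7,19-olide, 2β-OH) | C=C1/C=C\[C@H](O)[C@]2(C)[C@H]([C@@H](C)C(=O)C=C2)[C@@H](OC=O)[C@]2(OC(C)=O)[C@@H](C)C(=O)O[C@H]2[C@H]1Cl | intermediate
31 | 3α,4α-epoxy 2-epi-alcohol | C=C1[C@H]2O[C@H]2[C@H](O)[C@]2(C)[C@H]([C@@H](C)C(=O)C=C2)[C@@H](OC=O)[C@]2(OC(C)=O)[C@@H](C)C(=O)O[C@H]2[C@H]1Cl | intermediate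
32 | 3α,4α-epoxy 2-ketone | C=C1[C@H]2O[C@H]2C(=O)[C@]2(C)[C@H]([C@@H](C)C(=O)C=C2)[C@@H](OC=O)[C@]2(OC(C)=O)[C@@H](C)C(=O)O[C@H]2[C@H]1Cl | intermediate
33 | (2S)-epoxy alcohol (2α-OH) | C=C1[C@H]2O[C@H]2[C@@H](O)[C@]2(C)[C@H]([C@@H](C)C(=O)C=C2)[C@@H](OC=O)[C@]2(OC(C)=O)[C@@H](C)C(=O)O[C@H]2[C@H]1Cl | intermediate
34 | 2α-acetate (8-OAc, 9-O-formate, 12-oxo-13-ene) | C=C1[C@H]2O[C@H]2[C@@H](OC(C)=O)[C@]2(C)[C@H]([C@@H](C)C(=O)C=C2)[C@@H](OC=O)[C@]2(OC(C)=O)[C@@H](C)C(=O)O[C@H]2[C@H]1Cl | intermediate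
35 | 9-hydroxy 8-acetate | C=C1[C@H]2O[C@H]2[C@@H](OC(C)=O)[C@]2(C)[C@H]([C@@H](C)C(=O)C=C2)[C@@H](O)[C@]2(OC(C)=O)[C@@H](C)C(=O)O[C@H]2[C@H]1Cl | intermediate
36 | 9-acetate 8-ol enone | C=C1[C@H]2O[C@H]2[C@@H](OC(C)=O)[C@]2(C)[C@H]([C@@H](C)C(=O)C=C2)[C@@H](OC(C)=O)[C@]2(O)[C@@H](C)C(=O)O[C@H]2[C@H]1Cl | intermediate
37 | bis-epoxy 12-ketone | C=C1[C@H]2O[C@H]2[C@@H](OC(C)=O)[C@]2(C)[C@H]([C@@H](C)C(=O)[C@@H]3O[C@@H]32)[C@@H](OC(C)=O)[C@]2(O)[C@@H](C)C(=O)O[C@H]2[C@H]1Cl | intermediate
38 | CNP0141778.2, (1R,2S,3R,4R,6S,7R,8R,9R,10S,11R,12R,13S,14R,17R) | C=C1[C@H]2O[C@H]2[C@@H](OC(C)=O)[C@]2(C)[C@H]([C@@H](C)[C@@H](O)[C@@H]3O[C@@H]32)[C@@H](OC(C)=O)[C@]2(O)[C@@H](C)C(=O)O[C@H]2[C@H]1Cl | target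

**Step count**
- Total steps: 19.
- Longest linear sequence: 15 (steps 1–4, 7, 8, 11–19).

**Three steps most likely to fail**

Step 14 (the new electrocatalytic γ-chloroallylation ring closure). The risks are oligomerisation, protonation of the allylchromium and low turnover.
The fallback sets out from 25 and comes back at 30, and it replaces redox chromium chemistry by allylboration.
- Borylation of the allylic chloride with B2pin2, catalysed by zerovalent palladium (Pd2(dba)3, toluene, 50 °C), gives the E-γ-chloroallyl pinacol boronate F5.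
- The unmasking used in step 13 (CF3CO2H–H2O, then NaIO4) gives the boronate aldehyde F6.
- F6 closes the ring by thermal intramolecular allylboration through a closed chair; E-γ-chloroallylboronates are known to give anti chlorohydrins.
- Aqueous NaHCO3 work-up and catalytic pyridinium tosylate lactonise the product to 30.

Step 7 (Diels–Alder reaction of a hindered trisubstituted enal). The risks are low reactivity and hetero-Diels–Alder reaction at the aldehyde.
The fallback sets out from 9 and comes back at 16.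
- Ethyl vinyl ketone is silylated (TBSOTf, Et3N) to (Z)-3-(tert-butyldimethylsilyloxy)penta-1,3-diene F1.
- F1 is combined with 9 under Me2AlCl activation (CH2Cl2, −78 → −20 °C) in a Lewis-acid Diels–Alder reaction to give the silyl enol ether cycloadduct F2.
- Saegusa–Ito dehydrogenation with Pd(OAc)2 in MeCN then gives 16.

Step 11 (anti-Felkin sense at C2). The risk is that the aluminium phenoxide fails to override Felkin control.
The fallback sets out from 17 and comes back at 24.
- Acetylide 23 is added without the aluminium reagent to give the Felkin product, the (2S)-propargylic alcohol F3.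
- Dess–Martin oxidation gives the ynone F4.
- Felkin-controlled 1,2-delivery of hydride with iBu2AlH (1.1 equiv, toluene, −78 °C) now places hydrogen where the acetylide had entered and gives 24.

**Further compounds**
F1 | step 7 | (Z)-3-(tert-butyldimethylsilyloxy)penta-1,3-diene | C/C=C(\O[Si](C)(C)C(C)(C)C)C=C
F2 | step 7 | silyl enol ether cycloadduct (12-ene, C14 methylene, 11α-methyl) | O=C[C@]1(C)[C@H]([C@H](C)C(O[Si](C)(C)C(C)(C)C)=CC1)[C@H]2O[C@@H]3OC(C)(C)O[C@@H]3[C@@]2(OC(C)=O)[C@@H](C)C(=O)OC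
F3 | step 11 | (2S)-propargylic alcohol (2α-OH epimer of 24) | Cl/C=C(/CCl)C#C[C@@H](O)[C@]1(C)[C@H](C(C)=C(O[Si](CC)(CC)CC)C=C1)[C@H]2O[C@@H]3OC(C)(C)O[C@@H]3[C@@]2(OC(C)=O)[C@@H](C)C(=O)OC
F4 | step 11 | C2 ynone | Cl/C=C(/CCl)C#CC(=O)[C@]1(C)[C@H](C(C)=C(O[Si](CC)(CC)CC)C=C1)[C@H]2O[C@@H]3OC(C)(C)O[C@@H]3[C@@]2(OC(C)=O)[C@@H](C)C(=O)OC
F5 | step 14 | E-γ-chloroallyl pinacol boronate | Cl/C=C(/CB1OC(C)(C)C(C)(C)O1)\C=C/[C@H](O)[C@]1(C)[C@H](C(C)=C(O[Si](CC)(CC)CC)C=C1)[C@H]2O[C@@H]3OC(C)(C)O[C@@H]3[C@@]2(OC(C)=O)[C@@H](C)C(=O)OC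
F6 | step 14 | boronate aldehyde | Cl/C=C(/CB1OC(C)(C)C(C)(C)O1)\C=C/[C@H](O)[C@]1(C)[C@H]([C@@H](C)C(=O)C=C1)[C@@H](OC=O)[C@](C=O)(OC(C)=O)[C@@H](C)C(=O)OC
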